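**Retrosynthetic overview**

1. Numbering: ring A is the dibromophenol ring (C1 OH, C2 Br, C4 Br, C6 ether O); ring B is the tribromophenol ring (C1' ether O, C2' Br, C3' H, C4' Br, C5' Br, C6' OH).
2. The strategy rests on ring B: C6'(OH) sits between C1' and C5' like a ketone carbonyl between its two alpha carbons, and C2'–C3'–C4' is a three-carbon unit whose centre ends as H. Ring B is therefore cut at C1'–C2' and C4'–C5' into an aryloxyacetone and nitromalonaldehyde.
3. Ring A is bought as guaiacol. The O–C1' link is made as an alkyl aryl ether (chloroacetone) before ring B exists, and ring B is then grown on it as a 4-nitrophenol (nitro at C3').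
4. Endgame: demethylate; brominate C2, C4 and C5' under hydroxyl control while the nitro group blocks C3'; cap both hydroxyls as methyl ethers; reduce the nitro group so the amine directs bromine to C2' and C4'; remove nitrogen via the diazonium salt; demethylate.

Key step: step 2

Assumption: sodium nitromalonaldehyde is taken as the purchasable monohydrate (impact-sensitive, to be handled in small batches).

**Route**

Step 1
Reactants: 1 guaiacol (2-methoxyphenol); 2 chloroacetone
Product: 3 1-(2-methoxyphenoxy)propan-2-one
Conditions: K2CO3, KI (cat.), acetone, reflux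
Reagents that add atoms: none
Why: Williamson ether synthesis, in which the phenoxide of 1 displaces chloride from the activated alpha-chloro ketone by SN2 (iodide catalysis).

Step 2
Reactants: 3 1-(2-methoxyphenoxy)propan-2-one; 4 sodium nitromalonaldehyde
Product: 6 2-(2-methoxyphenoxy)-4-nitrophenol, via open-chain dienolate 5 (not isolated)
Conditions: NaOH (2 equiv), EtOH/H2O, 0 °C to rt, 3–5 d; then aq. HCl
Reagents that add atoms: none
Why: This is the nitromalonaldehyde synthesis of 4-nitrophenols from ketones that carry a CH group on each side of the carbonyl. The enolate of 3 at the more acidic aryloxymethylene carbon should add to one formyl group of 4 and lose water to give the open-chain dienolate 5 (C1'–C2' bond); the methyl carbon then enolises and attacks the remaining formyl group in a 6-(enolendo)-exo-trig intramolecular aldol (C5'–C4' bond), and loss of water with tautomerisation of the dienone gives the 4-nitrophenoxide. No stereocentre is formed. The step needs ring closure through carbon and reaction at both alpha carbons: closure through the enolate oxygen to a 2H-pyranol is reversible, whereas the carbon closure is drawn forward by aromatisation to a stabilised nitrophenoxide, and delocalisation in 5 lets the C1'–C2' bond turn into the geometry needed for closure. Because the three-carbon partner is symmetric, either order of the two condensations ends in the same phenol, so no regiochemical question arises.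

Step 3
Reactants: 6 2-(2-methoxyphenoxy)-4-nitrophenol
Product: 7 2-(2-hydroxyphenoxy)-4-nitrophenol
Conditions: BBr3 (3 equiv), CH2Cl2, −78 °C to rt; then H2O
Reagents that add atoms: none
Why: Lewis acid-mediated aryl methyl ether cleavage, in which BBr3 binds the methoxy oxygen and bromide removes the methyl group by SN2 while the diaryl ether and the nitro group stay intact.

Step 4
Reactants: 7 2-(2-hydroxyphenoxy)-4-nitrophenol
Product: 8 2-bromo-6-(3,5-dibromo-2-hydroxyphenoxy)-4-nitrophenol
Conditions: Br2 (3.05 equiv), AcOH, rt, then 50 °C
Reagents that add atoms: bromine, BrBr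
Why: Electrophilic aromatic bromination under hydroxyl control, the ring A hydroxyl directing to its free ortho (C2) and para (C4) positions and the ring B hydroxyl to its only free ortho position C5', because C3' is blocked by the nitro group, which also deactivates C2' and C4'.

Step 5
Reactants: 8 2-bromo-6-(3,5-dibromo-2-hydroxyphenoxy)-4-nitrophenol
Product: 9 1-bromo-3-(3,5-dibromo-2-methoxyphenoxy)-2-methoxy-5-nitrobenzene
Conditions: MeI (3 equiv), K2CO3, DMF, 40 °C
Reagents that add atoms: iodomethane, CI
Why: Williamson O-methylation of both phenoxides, which caps the hydroxyls so that the later aniline is not a 4-aminophenol that bromine would oxidise to a quinone imine.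

Step 6
Reactants: 9 1-bromo-3-(3,5-dibromo-2-methoxyphenoxy)-2-methoxy-5-nitrobenzene
Product: 10 3-bromo-5-(3,5-dibromo-2-methoxyphenoxy)-4-methoxyaniline
Conditions: SnCl2·2H2O, conc. HCl, EtOH, 70 °C; then aq. NaHCO3
Reagents that add atoms: none
Why: Chemoselective nitro-to-amine reduction by SnCl2 in acid, which leaves aryl bromides and ethers untouched where catalytic hydrogenation would risk hydrodebromination.

Step 7
Reactants: 10 3-bromo-5-(3,5-dibromo-2-methoxyphenoxy)-4-methoxyaniline
Product: 11 2,3,6-tribromo-5-(3,5-dibromo-2-methoxyphenoxy)-4-methoxyaniline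
Conditions: NBS (2.1 equiv), DMF, 0 °C to rt
Reagents that add atoms: N-bromosuccinimide, O=C1CCC(=O)N1Br
Why: Electrophilic aromatic bromination directed by the amino group, the strongest donor present, to its two free ortho positions C2' and C4' (its para position C6' carries the methoxy group), while the dibrominated ring A is too deactivated and hindered to compete.

Step 8
Reactants: 11 2,3,6-tribromo-5-(3,5-dibromo-2-methoxyphenoxy)-4-methoxyaniline
Product: 13 1,2,5-tribromo-4-(3,5-dibromo-2-methoxyphenoxy)-3-methoxybenzene, via arenediazonium hydrogen sulfate 12 (not isolated)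
Conditions: NaNO2, conc. H2SO4/AcOH, 0–5 °C; then 50% aq. H3PO2, 0 °C to rt
Reagents that add atoms: none
Why: Reductive deamination (hydrodediazoniation), in which nitrosylsulfuric acid diazotises the weakly basic 2,6-dibromoaniline and H3PO2 reduces the diazonium ion by a radical chain, leaving hydrogen at C3'.

Step 9
Reactants: 13 1,2,5-tribromo-4-(3,5-dibromo-2-methoxyphenoxy)-3-methoxybenzene
Product: 14 2,3,5-tribromo-6-(3,5-dibromo-2-hydroxyphenoxy)phenol (target)
Conditions: BBr3 (5 equiv), CH2Cl2, −78 °C to rt; then H2O
Reagents that add atoms: none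
Why: Double aryl methyl ether cleavage with BBr3, which spares the diaryl ether and the aryl bromides and frees both hydroxyls to give the target.

**Compound list**

1 | guaiacol (2-methoxyphenol) | COc1ccccc1O | starting material
2 | chloroacetone | CC(=O)CCl | starting material
3 | 1-(2-methoxyphenoxy)propan-2-one | CC(=O)COc1ccccc1OC | intermediate
4 | sodium nitromalonaldehyde (used as its monohydrate) | [Na+].O=C[C-](C=O)[N+](=O)[O-] | starting material
5 | sodium 4-(2-methoxyphenoxy)-2-nitro-5-oxohexa-1,3-dien-1-olate (alkene geometry mobile) | [Na+].CC(=O)C(Oc1ccccc1OC)=CC(=C[O-])[N+](=O)[O-] | intermediate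
6 | 2-(2-methoxyphenoxy)-4-nitrophenol | COc1ccccc1Oc1cc(ccc1O)[N+](=O)[O-] | intermediate
7 | 2-(2-hydroxyphenoxy)-4-nitrophenol | Oc1ccccc1Oc1cc(ccc1O)[N+](=O)[O-] | intermediate
8 | 2-bromo-6-(3,5-dibromo-2-hydroxyphenoxy)-4-nitrophenol | Oc1c(Br)cc(Br)cc1Oc1cc(cc(Br)c1O)[N+](=O)[O-] | intermediate
9 | 1-bromo-3-(3,5-dibromo-2-methoxyphenoxy)-2-methoxy-5-nitrobenzene | COc1c(Br)cc(Br)cc1Oc1cc(cc(Br)c1OC)[N+](=O)[O-] | intermediate
10 | 3-bromo-5-(3,5-dibromo-2-methoxyphenoxy)-4-methoxyaniline | COc1c(Br)cc(Br)cc1Oc1cc(N)cc(Br)c1OC | intermediate
11 | 2,3,6-tribromo-5-(3,5-dibromo-2-methoxyphenoxy)-4-methoxyaniline | COc1c(Br)cc(Br)cc1Oc1c(Br)c(N)c(Br)c(Br)c1OC | intermediate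
12 | 2,3,6-tribromo-5-(3,5-dibromo-2-methoxyphenoxy)-4-methoxybenzenediazonium hydrogen sulfate | COc1c(Br)cc(Br)cc1Oc1c(Br)c([N+]#N)c(Br)c(Br)c1OC.OS(=O)(=O)[O-] | intermediate
13 | 1,2,5-tribromo-4-(3,5-dibromo-2-methoxyphenoxy)-3-methoxybenzene | COc1c(Br)cc(Br)cc1Oc1c(Br)cc(Br)c(Br)c1OC | intermediate
14 | 2,3,5-tribromo-6-(3,5-dibromo-2-hydroxyphenoxy)phenol | Oc1c(Br)cc(Br)cc1Oc1c(Br)cc(Br)c(Br)c1O | target

Total step count: 9
Longest linear sequence: 9 steps (from guaiacol)

**Steps most likely to fail**

1. Step 2. Self-aldol condensation of the aryloxyacetone and base-induced breakdown of the nitromalonaldehyde anion may outrun the slow double condensation, or the sequence may stall after the first condensation. Fallback: the diaryl ether is made with both rings already aromatic. The fallback sets out from guaiacol 1, which is coupled with 2-bromo-1-methoxy-4-nitrobenzene (COc1ccc(cc1Br)[N+](=O)[O-]) in an Ullmann ether synthesis (CuI, N,N-dimethylglycine, Cs2CO3, dioxane, 100 °C) to give 1-methoxy-2-(2-methoxyphenoxy)-4-nitrobenzene F1. BBr3 in CH2Cl2 then cleaves both methyl ethers, and the route is rejoined at 7.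

2. Step 8. The diazonium ion of the crowded, doubly ortho-brominated ring may be diverted to the phenol or to azo and triazene coupling products before hydrogen transfer from H3PO2 takes place. Fallback: the fallback sets out from 11. It is diazotised as before to 12, which is captured with aqueous KI, a fast copper-free iodo-dediazoniation, to give 1,2,4-tribromo-5-(3,5-dibromo-2-methoxyphenoxy)-3-iodo-6-methoxybenzene F2. Chemoselective iodine–magnesium exchange with i-PrMgCl·LiCl in THF at −40 °C (iodide exchanges far faster than bromide) and protonation with MeOH then rejoin the route at 13.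

3. Step 4. Regiocontrol may be lost in the one-pot triple bromination, with ring A taking up a third bromine while ring B is still unreacted, so that bromination levels are mixed and hard to separate. Fallback: the brominations are spread over two better differentiated substrates. The fallback sets out from 6, which with Br2 (2 equiv) in AcOH should brominate para to the methoxy group (C4) and ortho to the ring B hydroxyl (C5') to give 2-bromo-6-(5-bromo-2-methoxyphenoxy)-4-nitrophenol F3. BBr3 demethylation gives 2-bromo-6-(5-bromo-2-hydroxyphenoxy)-4-nitrophenol F4, in which C2 is the only position still activated by a hydroxyl. One equivalent of Br2 in AcOH then rejoins the route at 8.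

**Further compounds**

F1 | step 2 | 1-methoxy-2-(2-methoxyphenoxy)-4-nitrobenzene | COc1ccccc1Oc1cc(ccc1OC)[N+](=O)[O-]
F2 | step 8 | 1,2,4-tribromo-5-(3,5-dibromo-2-methoxyphenoxy)-3-iodo-6-methoxybenzene | COc1c(Br)cc(Br)cc1Oc1c(Br)c(I)c(Br)c(Br)c1OC
F3 | step 4 | 2-bromo-6-(5-bromo-2-methoxyphenoxy)-4-nitrophenol | COc1ccc(Br)cc1Oc1cc(cc(Br)c1O)[N+](=O)[O-]
F4 | step 4 | 2-bromo-6-(5-bromo-2-hydroxyphenoxy)-4-nitrophenol | Oc1ccc(Br)cc1Oc1cc(cc(Br)c1O)[N+](=O)[O-]
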